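## Retrosynthetic overview
1. Megaphone 21 comes from mild hydrolysis of mixed ketal 20. Ketal 20 comes from oxidative 1,4-dimethoxylation of the fused dienol ether 18 with MeOH. This is the key C–O step: it forms C4–OMe and sets C4.
2. Dienol ether 18 comes from closing the carbocycle at C2–C3 (enol ether onto acetal) in 16. Enol ether 16 comes from methylenation of the quaternary lactone 14.
3. Lactone 14 comes from two face-selective enolate alkylations of the cis-lactone 8, with allyl added last. This sets C6.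
4. Lactone 8 comes from oxidative lactonisation of diol 6, which comes from hydroboration of 4. Alcohol 4 comes from catalytic asymmetric (Z)-crotylboration of aldehyde 1, which sets C7 and C8.
5. Ring order: the oxolane (lactone) ring forms first and the six-membered carbocycle second. The oxolane is opened in the last step.

Assumption: (R)-TRIP, (Z)-crotyl-Bpin and dimethyltitanocene are purchased, and (R)-TRIP is taken to give the R carbinol as it does with other aryl aldehydes.

## Route

Step 1
Reactants: 1 3,4,5-trimethoxybenzaldehyde; 2 (Z)-crotylboronic acid pinacol ester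
Product: 4 (1R,2S)-2-methyl-1-(3,4,5-trimethoxyphenyl)but-3-en-1-ol, via pinacol borate ester 3 (not isolated)
Conditions: (R)-TRIP (5 mol %), 4 Å MS, toluene, −30 °C; aq. NaHCO3 work-up
Reagents that add atoms: (Z)-crotylboronic acid pinacol ester (2), C/C=C\CB1OC(C)(C)C(C)(C)O1
Why: Chiral phosphoric acid-catalysed asymmetric crotylboration, in which the closed chair transition state turns the Z geometry into the syn C7/C8 relationship and the catalyst exposes the aldehyde face that gives the 1R carbinol, so both side-chain stereocentres are set here.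

Step 2
Reactants: 4 (1R,2S)-2-methyl-1-(3,4,5-trimethoxyphenyl)but-3-en-1-ol
Product: 6 (1R,2S)-2-methyl-1-(3,4,5-trimethoxyphenyl)butane-1,4-diol, via bis-9-BBN adduct 5 (not isolated)
Conditions: 9-BBN (2.2 equiv), THF, 0 °C to rt; then 3 M NaOH, 30 % H2O2, 0 °C to rt
Reagents that add atoms: hydrogen peroxide, OO; 9-BBN, [H]B1C2CCCC1CCC2 (boron, in 5 only)
Why: Anti-Markovnikov hydroboration–oxidation, in which 9-BBN puts boron only on the terminal alkene carbon (the free OH just consumes one equivalent) and alkaline peroxide replaces B by OH without touching either stereocentre.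

Step 3
Reactants: 6 (1R,2S)-2-methyl-1-(3,4,5-trimethoxyphenyl)butane-1,4-diol
Product: 8 (4S,5R)-4-methyl-5-(3,4,5-trimethoxyphenyl)oxolan-2-one (4,5-cis), via lactol 7 (not isolated)
Conditions: TEMPO (10 mol %), PhI(OAc)2 (2.5 equiv), CH2Cl2, rt
Reagents that add atoms: none
Why: TEMPO/PhI(OAc)2 oxidative lactonisation of a 1,4-diol, in which the primary alcohol is oxidised faster than the hindered benzylic one, the aldehyde closes to lactol 7, and 7 is oxidised on to the γ-lactone whose cis methyl/aryl pattern is the syn relationship from step 1.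

Step 4
Reactants: 8 (4S,5R)-4-methyl-5-(3,4,5-trimethoxyphenyl)oxolan-2-one; 9 3-bromo-1,1-dimethoxypropane
Product: 11 (3S,4S,5R)-3-(3,3-dimethoxypropyl)-4-methyl-5-(3,4,5-trimethoxyphenyl)oxolan-2-one (3,4-trans major), via lithium enolate 10 (not isolated)
Conditions: LDA (1.1 equiv), THF, −78 °C; 9 (1.5 equiv), DMPU, −78 to −20 °C
Reagents that add atoms: 3-bromo-1,1-dimethoxypropane (9), COC(CCBr)OC; LDA, CC(C)N([Li])C(C)C (lithium, in 10 only)
Why: SN2 alkylation of a γ-lactone lithium enolate with a primary bromide, in which the chain enters anti to the 4-methyl group, although this centre is flattened again in step 5 so its ratio does not matter.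

Step 5
Reactants: 11 (3S,4S,5R)-3-(3,3-dimethoxypropyl)-4-methyl-5-(3,4,5-trimethoxyphenyl)oxolan-2-one; 12 allyl bromide
Product: 14 (3S,4S,5R)-3-allyl-3-(3,3-dimethoxypropyl)-4-methyl-5-(3,4,5-trimethoxyphenyl)oxolan-2-one (allyl trans to 4-methyl and 5-aryl), via lithium enolate 13 (not isolated)
Conditions: LDA (1.2 equiv), THF, −78 °C; allyl bromide (2 equiv), −78 to −40 °C
Reagents that add atoms: allyl bromide (12), C=CCBr; LDA, CC(C)N([Li])C(C)C (lithium, in 13 only)
Why: Diastereoselective second enolate alkylation, in which methyl and aryl both shield one face of the planar enolate so allyl bromide attacks the other face and the quaternary carbon (C6 of megaphone) forms with allyl trans to the methyl group, which is why allyl is added last.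

Step 6
Reactants: 14 (3S,4S,5R)-3-allyl-3-(3,3-dimethoxypropyl)-4-methyl-5-(3,4,5-trimethoxyphenyl)oxolan-2-one; 15 dimethyltitanocene
Product: 16 (2R,3S,4S)-4-allyl-4-(3,3-dimethoxypropyl)-3-methyl-5-methylidene-2-(3,4,5-trimethoxyphenyl)oxolane
Conditions: Cp2TiMe2 (2.5 equiv), toluene, 70 °C, dark; filtration through basic alumina
Reagents that add atoms: dimethyltitanocene (15), C[Ti](C)(C1C=CC=C1)C1C=CC=C1
Why: Petasis methylenation of a lactone, in which non-basic Cp2Ti=CH2 exchanges C=O for C=CH2 (the future C2) by [2+2]/retro-[2+2], leaves acetal, alkene and stereocentres alone, and runs at 70 °C, far below the temperature needed for Cope rearrangement of the 1,5-diene.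

Step 7
Reactants: 16 (2R,3S,4S)-4-allyl-4-(3,3-dimethoxypropyl)-3-methyl-5-methylidene-2-(3,4,5-trimethoxyphenyl)oxolane
Product: 18 (2R,3S,3aR)-3a-allyl-3-methyl-2-(3,4,5-trimethoxyphenyl)-2,3,3a,4-tetrahydro-1-benzofuran (5,6- and 7,7a-double bonds), via allylic methyl ether 17 (not isolated)
Conditions: TMSOTf (2.3 equiv), 2,6-di-tert-butylpyridine (2.6 equiv), CH2Cl2, −78 to 0 °C; Et3N quench, basic alumina, keep at or below rt
Reagents that add atoms: none
Why: Intramolecular Mukaiyama-type addition of the enol ether to the acetal-derived oxocarbenium ion closes the six-membered ring (C2–C3), proton loss gives 17, and TMSOTf-induced vinylogous loss of the remaining methoxy group with deprotonation at C4 gives the conjugated dienol ether without touching any stereocentre.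

Step 8
Reactants: 18 (2R,3S,3aR)-3a-allyl-3-methyl-2-(3,4,5-trimethoxyphenyl)-2,3,3a,4-tetrahydro-1-benzofuran; 19 methanol
Product: 21 megaphone, via mixed methyl ketal 20 (not isolated)
Conditions: undivided cell, RVC anode/Pt cathode, (4-BrC6H4)3N (10 mol %), Et4NOTs, 2,6-lutidine, MeOH–CH2Cl2 4:1, 0 °C, +1.05 V vs SCE, 2.1 F/mol; then PPTS, THF–H2O, rt
Reagents that add atoms: methanol (19), CO; water, O
Why: Proposed new method: a potential-gated, triarylamine-mediated anodic 1,4-dimethoxylation of a ring-fused 1-alkoxycyclohexa-1,3-diene, in which the aminium ion (about +1.05 V) oxidises only the dienol ether (estimated +0.9 to +1.0 V) and not the trimethoxyarene (about +1.4 V) or the allyl group; methanol attacks the radical cation at the diene terminus C4, giving an O-stabilised allyl radical, from the face opposite the allyl group that the oxolane ring holds pseudo-axial, which sets 4R with OMe trans to allyl and cis to the side chain; a second electron transfer gives the oxocarbenium ion that is caught as ketal 20 (any C3 adduct re-ionises to the same cation), and mild acid hydrolysis then frees the enone and the C7–OH that the tether had masked; the closest known reaction types are the anodic 2,5-dimethoxylation of furans, the anodic methoxylation of enol ether radical cations and the peracid γ-hydroxylation of steroidal dienol ethers.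

## Compound list
1 | 3,4,5-trimethoxybenzaldehyde | COc1cc(C=O)cc(OC)c1OC | starting material
2 | (Z)-crotylboronic acid pinacol ester | C/C=C\CB1OC(C)(C)C(C)(C)O1 | starting material
3 | pinacol borate ester of 4 | C=C[C@H](C)[C@@H](OB1OC(C)(C)C(C)(C)O1)c1cc(OC)c(OC)c(OC)c1 | intermediate
4 | (1R,2S)-2-methyl-1-(3,4,5-trimethoxyphenyl)but-3-en-1-ol | C=C[C@H](C)[C@@H](O)c1cc(OC)c(OC)c(OC)c1 | intermediate
5 | bis-9-BBN adduct of 4 (boron on O-1 and on C-4) | C(C[C@H](C)[C@@H](OB1C2CCCC1CCC2)c1cc(OC)c(OC)c(OC)c1)B1C2CCCC1CCC2 | intermediate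
6 | (1R,2S)-2-methyl-1-(3,4,5-trimethoxyphenyl)butane-1,4-diol | OCC[C@H](C)[C@@H](O)c1cc(OC)c(OC)c(OC)c1 | intermediate
7 | (4S,5R)-4-methyl-5-(3,4,5-trimethoxyphenyl)oxolan-2-ol (anomers) | OC1C[C@H](C)[C@H](c2cc(OC)c(OC)c(OC)c2)O1 | intermediate
8 | (4S,5R)-4-methyl-5-(3,4,5-trimethoxyphenyl)oxolan-2-one | O=C1C[C@H](C)[C@H](c2cc(OC)c(OC)c(OC)c2)O1 | intermediate
9 | 3-bromo-1,1-dimethoxypropane | COC(CCBr)OC | starting material
10 | lithium enolate of 8 | [Li]OC1=C[C@H](C)[C@H](c2cc(OC)c(OC)c(OC)c2)O1 | intermediate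
11 | (3S,4S,5R)-3-(3,3-dimethoxypropyl)-4-methyl-5-(3,4,5-trimethoxyphenyl)oxolan-2-one | O=C1[C@@H](CCC(OC)OC)[C@H](C)[C@H](c2cc(OC)c(OC)c(OC)c2)O1 | intermediate
12 | allyl bromide | C=CCBr | starting material
13 | lithium enolate of 11 | [Li]OC1=C(CCC(OC)OC)[C@H](C)[C@H](c2cc(OC)c(OC)c(OC)c2)O1 | intermediate
14 | (3S,4S,5R)-3-allyl-3-(3,3-dimethoxypropyl)-4-methyl-5-(3,4,5-trimethoxyphenyl)oxolan-2-one | O=C1[C@](CC=C)(CCC(OC)OC)[C@H](C)[C@H](c2cc(OC)c(OC)c(OC)c2)O1 | intermediate
15 | dimethyltitanocene (Petasis reagent) | C[Ti](C)(C1C=CC=C1)C1C=CC=C1 | starting material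
16 | (2R,3S,4S)-4-allyl-4-(3,3-dimethoxypropyl)-3-methyl-5-methylidene-2-(3,4,5-trimethoxyphenyl)oxolane | C=C1[C@](CC=C)(CCC(OC)OC)[C@H](C)[C@H](c2cc(OC)c(OC)c(OC)c2)O1 | intermediate
17 | (2R,3S,3aS)-3a-allyl-6-methoxy-3-methyl-2-(3,4,5-trimethoxyphenyl)-2,3,3a,4,5,6-hexahydro-1-benzofuran (C6 epimers) | C=CC[C@]12CCC(OC)C=C1O[C@@H](c1cc(OC)c(OC)c(OC)c1)[C@H]2C | intermediate
18 | (2R,3S,3aR)-3a-allyl-3-methyl-2-(3,4,5-trimethoxyphenyl)-2,3,3a,4-tetrahydro-1-benzofuran | C=CC[C@]12CC=CC=C1O[C@@H](c1cc(OC)c(OC)c(OC)c1)[C@H]2C | intermediate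
19 | methanol | CO | starting material
20 | (2R,3S,3aR,5R,7aR)-3a-allyl-5,7a-dimethoxy-3-methyl-2-(3,4,5-trimethoxyphenyl)-2,3,3a,4,5,7a-hexahydro-1-benzofuran (cis-fused) | C=CC[C@]12C[C@@H](OC)C=C[C@@]1(OC)O[C@@H](c1cc(OC)c(OC)c(OC)c1)[C@H]2C | intermediate
21 | megaphone, (4R,6R)-6-[(1R,2S)-1-hydroxy-1-(3,4,5-trimethoxyphenyl)propan-2-yl]-4-methoxy-6-(prop-2-enyl)cyclohex-2-en-1-one | C=CC[C@]1([C@H](C)[C@@H](O)c2cc(OC)c(OC)c(OC)c2)C[C@@H](OC)C=CC1=O | target

## Step count
Total step count: 8. Longest linear sequence: 8 (from 1; all other components are purchased).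

## Steps most likely to fail

**Step 8 (the proposed new step).** The risks are competing oxidation of the trimethoxyarene, attack of methanol at C2, and modest facial selectivity at C4.
- The fallback uses known chemistry. It sets out from 18 and comes back at 20.
- Rubottom-type oxidation of the dienol ether with DMDO in MeOH–CH2Cl2 at −78 °C epoxidises the electron-rich distal double bond, again opposite the allyl group.
- Methanol then opens the vinylogous oxocarbenium ion to (2R,3S,3aR,5R,7aR)-3a-allyl-7a-methoxy-3-methyl-2-(3,4,5-trimethoxyphenyl)-2,3,3a,4,5,7a-hexahydro-1-benzofuran-5-ol F1.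
- In this hydroxy ketal the C7 oxygen is still tied up in the ketal, so Williamson methylation of the only free OH (NaH, MeI, THF) gives 20. This is hydrolysed to 21 as in the route.

**Step 7.** The cascade may stop at 17, or the Lewis acid may ionise the benzylic C–O bond.
- The fallback sets out from 14, so it also avoids step 6, and comes back at 18.
- MeLi (1.1 equiv, THF, −78 °C) adds once to the hindered lactone to give the methyl lactol (3S,4S,5R)-3-allyl-3-(3,3-dimethoxypropyl)-2,4-dimethyl-5-(3,4,5-trimethoxyphenyl)oxolan-2-ol F2.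
- 1 M HCl/THF unmasks the keto aldehyde (4S)-4-acetyl-4-[(1R,2S)-1-hydroxy-1-(3,4,5-trimethoxyphenyl)propan-2-yl]hept-6-enal F3.
- Piperidinium acetate closes it by intramolecular aldol condensation to the enone 4-demethoxymegaphone F4.
- HC(OMe)3 with PPTS in CH2Cl2 at rt converts the hydroxy enone into 18, the standard dienol ether formation of enones.

**Step 4.** The unactivated, elimination-prone bromide may alkylate the enolate poorly.
- The fallback sets out from 8 and comes back at 11.
- The enolate is alkylated with the far more reactive allyl bromide 12 to give (3S,4S,5R)-3-allyl-4-methyl-5-(3,4,5-trimethoxyphenyl)oxolan-2-one F5.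
- Hydroboration with 9-BBN and NaBO3 oxidation gives the 3-(3-hydroxypropyl) lactone F6.
- Dess–Martin oxidation gives the 3-(3-oxopropyl) lactone F7.
- HC(OMe)3 with PPTS in MeOH gives the dimethyl acetal 11.

## Further compounds
F1 | step 8 | (2R,3S,3aR,5R,7aR)-3a-allyl-7a-methoxy-3-methyl-2-(3,4,5-trimethoxyphenyl)-2,3,3a,4,5,7a-hexahydro-1-benzofuran-5-ol | C=CC[C@]12C[C@@H](O)C=C[C@@]1(OC)O[C@@H](c1cc(OC)c(OC)c(OC)c1)[C@H]2C
F2 | step 7 | (3S,4S,5R)-3-allyl-3-(3,3-dimethoxypropyl)-2,4-dimethyl-5-(3,4,5-trimethoxyphenyl)oxolan-2-ol (anomers) | CC1(O)[C@](CC=C)(CCC(OC)OC)[C@H](C)[C@H](c2cc(OC)c(OC)c(OC)c2)O1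
F3 | step 7 | (4S)-4-acetyl-4-[(1R,2S)-1-hydroxy-1-(3,4,5-trimethoxyphenyl)propan-2-yl]hept-6-enal | CC(=O)[C@](CC=C)(CCC=O)[C@H](C)[C@@H](O)c1cc(OC)c(OC)c(OC)c1
F4 | step 7 | 4-demethoxymegaphone, (6S)-6-allyl-6-[(1R,2S)-1-hydroxy-1-(3,4,5-trimethoxyphenyl)propan-2-yl]cyclohex-2-en-1-one | C=CC[C@]1([C@H](C)[C@@H](O)c2cc(OC)c(OC)c(OC)c2)CCC=CC1=O
F5 | step 4 | (3S,4S,5R)-3-allyl-4-methyl-5-(3,4,5-trimethoxyphenyl)oxolan-2-one | O=C1[C@@H](CC=C)[C@H](C)[C@H](c2cc(OC)c(OC)c(OC)c2)O1
F6 | step 4 | (3S,4S,5R)-3-(3-hydroxypropyl)-4-methyl-5-(3,4,5-trimethoxyphenyl)oxolan-2-one | O=C1[C@@H](CCCO)[C@H](C)[C@H](c2cc(OC)c(OC)c(OC)c2)O1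
F7 | step 4 | 3-[(3S,4S,5R)-4-methyl-2-oxo-5-(3,4,5-trimethoxyphenyl)oxolan-3-yl]propanal | O=C1[C@@H](CCC=O)[C@H](C)[C@H](c2cc(OC)c(OC)c(OC)c2)O1
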